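The target is cut at the C6–C(benzylic) bond: the CH(pentyl)CH2CO2H arm is treated as a ring-opened 4-pentyl lactol closed on O7. The key step exploits that C6 is the only unsubstituted carbon of benzene ring A and lies between the O5 and O7 hydroxyls. In one operation a chiral secondary amine joins (E)-oct-2-enal to C6, sets the benzylic stereocentre and closes a temporary lactol ring C on the neighbouring 7-OH. Its precursor is the complete (2R,3R)-5,7-dihydroxy-2,3-dimethyl-8-prenylchroman-4-one, built from an Evans aldol unit and phloroglucinol by Mitsunobu closure of ring B and a Claisen–Cope prenyl shift.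

Key step: step 12

Remark on the chemistry: chromanone numbering (O1, C2, C3, C4=O, C4a, C5 to C8, C8a) is used for all bicyclic compounds; ring A is the benzene ring, ring B the pyranone, ring C the temporary lactol or lactone ring, and prenyl stands for 3-methylbut-2-enyl.

Step 1
Reactants: 1 (R)-4-benzyl-3-propionyloxazolidin-2-one; 2 acetaldehyde
Product: 4 (R)-4-benzyl-3-[(2R,3S)-3-hydroxy-2-methylbutanoyl]oxazolidin-2-one, via Z-dibutylboron enolate 3 (not isolated)
Conditions: Bu2BOTf, i-Pr2NEt, CH2Cl2, 0 °C; then MeCHO, −78 → 0 °C; then pH 7 buffer, MeOH, 30% H2O2, 0 °C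
Reagents that add atoms: none
Why: Evans syn aldol reaction, in which the Z-boron enolate 3 reacts through a Zimmerman–Traxler chair on the face away from the benzyl group of the (R)-auxiliary and so should set the 2R,3S (syn) pair.

Step 2
Reactants: 4 (R)-4-benzyl-3-[(2R,3S)-3-hydroxy-2-methylbutanoyl]oxazolidin-2-one
Product: 5 (2R,3S)-3-hydroxy-N-methoxy-N,2-dimethylbutanamide
Conditions: MeONHMe·HCl, AlMe3, CH2Cl2, −10 → 0 °C; then H2O
Reagents that add atoms: N,O-dimethylhydroxylamine hydrochloride, CNOC.Cl
Why: Weinreb transamidation, in which the aluminium amide, helped by the free β-hydroxyl, cleaves the exocyclic acyl C–N bond of the imide without touching either stereocentre and releases the auxiliary for recovery.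

Step 3
Reactants: 5 (2R,3S)-3-hydroxy-N-methoxy-N,2-dimethylbutanamide
Product: 6 (2R,3S)-3-(tert-butyldimethylsilyloxy)-N-methoxy-N,2-dimethylbutanamide
Conditions: TBSCl, imidazole, DMF, rt
Reagents that add atoms: tert-butyldimethylsilyl chloride, CC(C)(C)[Si](C)(C)Cl
Why: Standard silyl ether formation masks the carbinol so that it is neither deprotonated nor eliminated in the aryllithium step.

Step 4
Reactants: 7 phloroglucinol
Product: 8 1,3,5-tris(methoxymethoxy)benzene
Conditions: MOMCl, i-Pr2NEt, CH2Cl2/DMF, 0 °C → rt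
Reagents that add atoms: chloromethyl methyl ether, COCCl
Why: Threefold O-alkylation (MOM ether formation) gives the symmetrical arene whose acetal oxygens direct the lithiation of the next step.

Step 5
Reactants: 8 1,3,5-tris(methoxymethoxy)benzene; 6 (2R,3S)-3-(tert-butyldimethylsilyloxy)-N-methoxy-N,2-dimethylbutanamide
Product: 10 (2R,3S)-3-(tert-butyldimethylsilyloxy)-2-methyl-1-[2,4,6-tris(methoxymethoxy)phenyl]butan-1-one, via 2,4,6-tris(methoxymethoxy)phenyllithium 9 (not isolated)
Conditions: n-BuLi, THF, 0 °C; then 6, −78 → 0 °C; then H2O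
Reagents that add atoms: none
Why: Directed ortho-metalation between two OMOM groups gives aryllithium 9, and its addition to the Weinreb amide (Weinreb ketone synthesis) should stop at the chelated tetrahedral adduct, so the ketone forms only on work-up, without over-addition or epimerisation of the α-carbon.

Step 6
Reactants: 10 (2R,3S)-3-(tert-butyldimethylsilyloxy)-2-methyl-1-[2,4,6-tris(methoxymethoxy)phenyl]butan-1-one
Product: 11 (2R,3S)-3-hydroxy-2-methyl-1-(2,4,6-trihydroxyphenyl)butan-1-one
Conditions: HCl (2 M in MeOH), 25 → 40 °C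
Reagents that add atoms: none
Why: Acid-catalysed acetal and silyl ether methanolysis removes all three MOM groups and the TBS group together, which avoids any need to tell the ortho from the para MOM groups, and the hydrogen-bonded acylphloroglucinol ketone should resist enolisation so that both aldol centres are kept.

Step 7
Reactants: 11 (2R,3S)-3-hydroxy-2-methyl-1-(2,4,6-trihydroxyphenyl)butan-1-one
Product: 12 (2R,3R)-5,7-dihydroxy-2,3-dimethylchroman-4-one
Conditions: PPh3, DIAD, THF (high dilution), 0 °C → rt
Reagents that add atoms: none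
Why: Intramolecular Mitsunobu etherification, in which one of the two equivalent ortho-phenols displaces the oxyphosphonium group in a 6-exo-tet SN2 closure of ring B with inversion, so that the 3S carbinol becomes C2 (R) while the aldol α-carbon becomes C3 (R), the trans and thermodynamically preferred arrangement.

Step 8
Reactants: 12 (2R,3R)-5,7-dihydroxy-2,3-dimethylchroman-4-one
Product: 13 (2R,3R)-5-hydroxy-2,3-dimethyl-4-oxochroman-7-yl acetate
Conditions: Ac2O (1.05 equiv), pyridine, CH2Cl2, 0 °C
Reagents that add atoms: acetic anhydride, CC(=O)OC(C)=O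
Why: Selective O-acylation, because the 7-OH is free and the more acidic phenol whereas the 5-OH is tied up in a hydrogen bond to the C4 carbonyl, so one equivalent of anhydride should give the 7-monoacetate.

Step 9
Reactants: 13 (2R,3R)-5-hydroxy-2,3-dimethyl-4-oxochroman-7-yl acetate; 14 3-methylbut-2-en-1-ol (prenol)
Product: 15 (2R,3R)-2,3-dimethyl-5-(3-methylbut-2-enyloxy)-4-oxochroman-7-yl acetate
Conditions: PPh3, DIAD, THF, 0 °C → rt
Reagents that add atoms: none
Why: Mitsunobu etherification alkylates the hydrogen-bonded 5-OH with the primary allylic alcohol under neutral conditions, a known route to 5-O-prenyl ethers of 7-O-acyl-5-hydroxychromanones that avoids the C-alkylation seen with prenyl halides and base.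

Step 10
Reactants: 15 (2R,3R)-2,3-dimethyl-5-(3-methylbut-2-enyloxy)-4-oxochroman-7-yl acetate
Product: 17 (2R,3R)-5-hydroxy-2,3-dimethyl-8-(3-methylbut-2-enyl)-4-oxochroman-7-yl acetate, via C6 dienone 16 (not isolated)
Conditions: Eu(fod)3 [europium tris(6,6,7,7,8,8,8-heptafluoro-2,2-dimethyloctane-3,5-dionate)] (10 mol %), CHCl3, 60 °C
Reagents that add atoms: none
Why: Tandem Claisen–Cope rearrangement, in which chelation of Eu(fod)3 between the C4 carbonyl and O5 speeds the first [3,3] shift to C6 (dienone 16) and a second [3,3] shift carries the reversed prenyl group on to C8, para to O5, where tautomerisation restores the phenol and the linear prenyl unit.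

Step 11
Reactants: 17 (2R,3R)-5-hydroxy-2,3-dimethyl-8-(3-methylbut-2-enyl)-4-oxochroman-7-yl acetate
Product: 18 (2R,3R)-5,7-dihydroxy-2,3-dimethyl-8-(3-methylbut-2-enyl)chroman-4-one
Conditions: K2CO3 (0.2 equiv), MeOH, 0 °C; then aq NH4Cl
Reagents that add atoms: none
Why: Base-catalysed transesterification of the aryl acetate frees the 7-OH without acid, which protects the neighbouring prenyl group from cyclisation, and under conditions too mild to open or epimerise the trans-chromanone.

Step 12
Reactants: 18 (2R,3R)-5,7-dihydroxy-2,3-dimethyl-8-(3-methylbut-2-enyl)chroman-4-one; 19 (E)-oct-2-enal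
Product: 22 lactol (2R,3R,6R)-5,8-dihydroxy-2,3-dimethyl-10-(3-methylbut-2-enyl)-6-pentyl-2,3,7,8-tetrahydro-4H,6H-pyrano[3,2-g]chromen-4-one as C8 anomers, via octenal iminium ion 20 (not isolated), via ring-open aldehyde 21 (not isolated)
Conditions: (S)-2-[diphenyl(trimethylsilyloxy)methyl]pyrrolidine (20 mol %), PhCO2H (20 mol %), toluene, 0 °C → rt
Reagents that add atoms: none
Why: Proposed new method: the (S)-amine condenses with the enal to the E, s-trans iminium ion 20, whose diphenyl(trimethylsilyloxy)methyl group blocks one face of the β-carbon, so C6 of 18 (ortho to O5 and O7, para to O1, meta to the acyl carbon) adds from the open face, the dienone rearomatises, and hydrolysis of the enamine releases aldehyde 21 and the catalyst. The 7-OH then closes ring C by a 6-exo-trig hemiacetalisation, which pulls the reversible addition forward. The closest known reaction type is the amine-catalysed enantioselective Friedel–Crafts alkylation–hemiacetalisation of naphthols and electron-rich phenols with enals to 4-substituted chroman-2-ols, and an acyl-bearing, pentasubstituted phloroglucinol-type nucleophile is new for it. The benzylic centre (R) should be set by the catalyst alone, since C2 and C3 are remote, and the anomeric centre is left uncontrolled because it is oxidised in the next step. The step needs 1,4- over 1,2-addition, C- over O-alkylation and one π-face: the hindered iminium ion directs attack to the β-carbon, O-addition is reversible whereas C-addition is locked by the lactol, C6 is the only aromatic C–H, and which hydroxyl closes the lactol is immaterial because step 14 opens the ring again.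

Step 13
Reactants: 22 lactol (2R,3R,6R)-5,8-dihydroxy-2,3-dimethyl-10-(3-methylbut-2-enyl)-6-pentyl-2,3,7,8-tetrahydro-4H,6H-pyrano[3,2-g]chromen-4-one
Product: 23 lactone (2R,3R,6R)-5-hydroxy-2,3-dimethyl-10-(3-methylbut-2-enyl)-6-pentyl-2,3,6,7-tetrahydro-4H,8H-pyrano[3,2-g]chromene-4,8-dione
Conditions: [C5H5NH][CrO3Cl] (pyridinium chlorochromate), NaOAc, CH2Cl2, rt
Reagents that add atoms: none
Why: Oxidation of a cyclic hemiacetal to the lactone converges both anomers to one dihydrocoumarin, and under buffered conditions the hydrogen-bonded 5-OH, the trisubstituted alkene and the non-enolisable benzylic centre should be untouched.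

Step 14
Reactants: 23 lactone (2R,3R,6R)-5-hydroxy-2,3-dimethyl-10-(3-methylbut-2-enyl)-6-pentyl-2,3,6,7-tetrahydro-4H,8H-pyrano[3,2-g]chromene-4,8-dione
Product: 25 methyl (R)-3-[(2R,3R)-5-hydroxy-7-methoxy-2,3-dimethyl-8-(3-methylbut-2-enyl)-4-oxochroman-6-yl]octanoate, via ring-opened phenoxide ester 24 (not isolated)
Conditions: K2CO3 (2 equiv), MeI (1.3 equiv), MeOH/acetone, 0 °C → rt
Reagents that add atoms: methanol, CO; iodomethane, CI
Why: Methanolysis of the aryl lactone gives ester 24 as its 7-phenoxide, which MeI methylates (Williamson ether synthesis), while the 5-OH should stay free because its hydrogen bond to the C4 carbonyl makes it much the weaker nucleophile.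

Step 15
Reactants: 25 methyl (R)-3-[(2R,3R)-5-hydroxy-7-methoxy-2,3-dimethyl-8-(3-methylbut-2-enyl)-4-oxochroman-6-yl]octanoate
Product: 26 (R)-3-[(2R,3R)-5-hydroxy-7-methoxy-2,3-dimethyl-8-(3-methylbut-2-enyl)-4-oxochroman-6-yl]octanoic acid (CNP0217102.2)
Conditions: LiOH, THF/H2O, 0 °C → rt; then 1 M HCl to pH 3
Reagents that add atoms: lithium hydroxide, [Li+].[OH-]
Why: Saponification of an unhindered methyl ester at low temperature should leave C2 and C3 intact, because the ketone is deactivated as the 5-phenoxide and trans is the thermodynamic isomer, and the benzylic centre is not acidic.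

Compound list
1 | (R)-4-benzyl-3-propionyloxazolidin-2-one | CCC(=O)N1C(=O)OC[C@H]1Cc1ccccc1 | starting material
2 | acetaldehyde | CC=O | starting material
3 | Z-dibutylboron enolate of 1 | C/C=C(\OB(CCCC)CCCC)N1C(=O)OC[C@H]1Cc1ccccc1 | intermediate
4 | (R)-4-benzyl-3-[(2R,3S)-3-hydroxy-2-methylbutanoyl]oxazolidin-2-one | C[C@H](O)[C@@H](C)C(=O)N1C(=O)OC[C@H]1Cc1ccccc1 | intermediate
5 | (2R,3S)-3-hydroxy-N-methoxy-N,2-dimethylbutanamide | C[C@H](O)[C@@H](C)C(=O)N(C)OC | intermediate
6 | (2R,3S)-3-(tert-butyldimethylsilyloxy)-N-methoxy-N,2-dimethylbutanamide | C[C@H](O[Si](C)(C)C(C)(C)C)[C@@H](C)C(=O)N(C)OC | intermediate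
7 | phloroglucinol | Oc1cc(O)cc(O)c1 | starting material
8 | 1,3,5-tris(methoxymethoxy)benzene | COCOc1cc(OCOC)cc(OCOC)c1 | intermediate
9 | 2,4,6-tris(methoxymethoxy)phenyllithium | [Li]c1c(OCOC)cc(OCOC)cc1OCOC | intermediate
10 | (2R,3S)-3-(tert-butyldimethylsilyloxy)-2-methyl-1-[2,4,6-tris(methoxymethoxy)phenyl]butan-1-one | C[C@H](O[Si](C)(C)C(C)(C)C)[C@@H](C)C(=O)c1c(OCOC)cc(OCOC)cc1OCOC | intermediate
11 | (2R,3S)-3-hydroxy-2-methyl-1-(2,4,6-trihydroxyphenyl)butan-1-one | C[C@H](O)[C@@H](C)C(=O)c1c(O)cc(O)cc1O | intermediate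
12 | (2R,3R)-5,7-dihydroxy-2,3-dimethylchroman-4-one | Oc1cc(O)c2c(c1)O[C@H](C)[C@@H](C)C2=O | intermediate
13 | (2R,3R)-5-hydroxy-2,3-dimethyl-4-oxochroman-7-yl acetate | CC(=O)Oc1cc(O)c2c(c1)O[C@H](C)[C@@H](C)C2=O | intermediate
14 | 3-methylbut-2-en-1-ol (prenol) | CC(C)=CCO | starting material
15 | (2R,3R)-2,3-dimethyl-5-(3-methylbut-2-enyloxy)-4-oxochroman-7-yl acetate | CC(=O)Oc1cc(OCC=C(C)C)c2c(c1)O[C@H](C)[C@@H](C)C2=O | intermediate
16 | (2R,3R)-2,3-dimethyl-6-(2-methylbut-3-en-2-yl)-4,5-dioxo-3,4,5,6-tetrahydro-2H-chromen-7-yl acetate (C6 epimers) | CC(=O)OC1=CC2=C(C(=O)C1C(C)(C)C=C)C(=O)[C@H](C)[C@@H](C)O2 | intermediate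
17 | (2R,3R)-5-hydroxy-2,3-dimethyl-8-(3-methylbut-2-enyl)-4-oxochroman-7-yl acetate | CC(=O)Oc1cc(O)c2c(c1CC=C(C)C)O[C@H](C)[C@@H](C)C2=O | intermediate
18 | (2R,3R)-5,7-dihydroxy-2,3-dimethyl-8-(3-methylbut-2-enyl)chroman-4-one | Oc1cc(O)c2c(c1CC=C(C)C)O[C@H](C)[C@@H](C)C2=O | intermediate
19 | (E)-oct-2-enal | CCCCC/C=C/C=O | starting material
20 | E-iminium benzoate from 19 and (S)-2-[diphenyl(trimethylsilyloxy)methyl]pyrrolidine | CCCCC/C=C/C=[N+]1\CCC[C@H]1C(c1ccccc1)(c1ccccc1)O[Si](C)(C)C.[O-]C(=O)c1ccccc1 | intermediate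
21 | (R)-3-[(2R,3R)-5,7-dihydroxy-2,3-dimethyl-8-(3-methylbut-2-enyl)-4-oxochroman-6-yl]octanal | CCCCC[C@H](CC=O)c1c(O)c2c(c(CC=C(C)C)c1O)O[C@H](C)[C@@H](C)C2=O | intermediate
22 | (2R,3R,6R)-5,8-dihydroxy-2,3-dimethyl-10-(3-methylbut-2-enyl)-6-pentyl-2,3,7,8-tetrahydro-4H,6H-pyrano[3,2-g]chromen-4-one (C8 anomers) | CCCCC[C@@H]1CC(O)Oc2c1c(O)c1c(c2CC=C(C)C)O[C@H](C)[C@@H](C)C1=O | intermediate
23 | (2R,3R,6R)-5-hydroxy-2,3-dimethyl-10-(3-methylbut-2-enyl)-6-pentyl-2,3,6,7-tetrahydro-4H,8H-pyrano[3,2-g]chromene-4,8-dione | CCCCC[C@@H]1CC(=O)Oc2c1c(O)c1c(c2CC=C(C)C)O[C@H](C)[C@@H](C)C1=O | intermediate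
24 | methyl (R)-3-[(2R,3R)-5,7-dihydroxy-2,3-dimethyl-8-(3-methylbut-2-enyl)-4-oxochroman-6-yl]octanoate (present as its potassium 7-phenoxide, drawn neutral) | CCCCC[C@H](CC(=O)OC)c1c(O)c2c(c(CC=C(C)C)c1O)O[C@H](C)[C@@H](C)C2=O | intermediate
25 | methyl (R)-3-[(2R,3R)-5-hydroxy-7-methoxy-2,3-dimethyl-8-(3-methylbut-2-enyl)-4-oxochroman-6-yl]octanoate | CCCCC[C@H](CC(=O)OC)c1c(O)c2c(c(CC=C(C)C)c1OC)O[C@H](C)[C@@H](C)C2=O | intermediate
26 | (R)-3-[(2R,3R)-5-hydroxy-7-methoxy-2,3-dimethyl-8-(3-methylbut-2-enyl)-4-oxochroman-6-yl]octanoic acid (CNP0217102.2) | CCCCC[C@H](CC(=O)O)c1c(O)c2c(c(CC=C(C)C)c1OC)O[C@H](C)[C@@H](C)C2=O | target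

Total step count: 15.
Longest linear sequence: 14 steps (steps 1 to 3 and 5 to 15, counted from compound 1); step 4 is a one-step side branch.

Steps most likely to fail

Step 12 (the proposed new method). The C4 acyl group may leave C6 too weak a nucleophile for the iminium ion. Condensation at the aldehyde carbon (1,2-addition and loss of the amine, leading towards chromene formation), reversible O-addition or incomplete face control could then take over. The fallback sets out from 18 and uses the known domino Knoevenagel–Michael–lactonisation of phloroglucinol-type phenols with an aldehyde and Meldrum's acid. Hexanal and 2,2-dimethyl-1,3-dioxane-4,6-dione would condense (pyridine or Et3N, MeCN, rt → 60 °C) to 5-hexylidene-2,2-dimethyl-1,3-dioxane-4,6-dione F1. C6 of 18 would add to F1, and acylation of the neighbouring phenol with loss of acetone and CO2 would give the dihydrocoumarin directly. This reaction has no control at the benzylic carbon, so lactone 23 should form together with its benzylic epimer, the (2R,3R,6S)-lactone F2. The two are diastereomers and would be separated by chromatography. The fallback comes back to the route at 23 and makes step 13 unnecessary.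

Step 10. The rearrangement may stop after the first [3,3] shift, through tautomerisation of the C6 dienone before the Cope step, or the Lewis acid may simply cleave the allylic ether. The fallback sets out from 12 and replaces the prenyl walk by direct Friedel–Crafts C-prenylation with 2-methylbut-3-en-2-ol and BF3·OEt2 in dioxane at rt. This is a known but unselective way to C-prenylated 5,7-dihydroxychromanones and flavanones. It should give 18 together with the regioisomer (2R,3R)-5,7-dihydroxy-2,3-dimethyl-6-(3-methylbut-2-enyl)chroman-4-one F3, which would be removed by chromatography. The fallback comes back at 18 and bypasses steps 8 to 11.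

Step 7. The oxyphosphonium salt of the β-hydroxy ketone may eliminate to the conjugated enone faster than the phenol displaces it, and unselective re-addition of the phenol would then erode the configuration at C2. The fallback sets C2 by a catalyst-controlled C–O bond formation instead of an SN2 inversion and sets out from 7. Friedel–Crafts acylation with (E)-2-methylbut-2-enoyl chloride (AlCl3, PhNO2, rt) would give (E)-2-methyl-1-(2,4,6-trihydroxyphenyl)but-2-en-1-one F4. The known cinchona-alkaloid-catalysed intramolecular oxa-Michael addition of o-tigloylphenols (quinine, or quinidine if the sense of induction requires it, PhCl, rt) should then close ring B in the 2R series as a cis/trans mixture. The cis isomer (2R,3S)-5,7-dihydroxy-2,3-dimethylchroman-4-one F5 would be converted to the trans isomer by epimerisation at C3 with a mild amine base. Enantiomeric purity would be raised by recrystallisation if needed. The fallback comes back at 12.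

Further compounds
F1 | step 12 | 5-hexylidene-2,2-dimethyl-1,3-dioxane-4,6-dione | CCCCCC=C1C(=O)OC(C)(C)OC1=O
F2 | step 12 | (2R,3R,6S)-5-hydroxy-2,3-dimethyl-10-(3-methylbut-2-enyl)-6-pentyl-2,3,6,7-tetrahydro-4H,8H-pyrano[3,2-g]chromene-4,8-dione | CCCCC[C@H]1CC(=O)Oc2c1c(O)c1c(c2CC=C(C)C)O[C@H](C)[C@@H](C)C1=O
F3 | step 10 | (2R,3R)-5,7-dihydroxy-2,3-dimethyl-6-(3-methylbut-2-enyl)chroman-4-one | Oc1c(CC=C(C)C)c(O)c2c(c1)O[C@H](C)[C@@H](C)C2=O
F4 | step 7 | (E)-2-methyl-1-(2,4,6-trihydroxyphenyl)but-2-en-1-one | C/C=C(\C)C(=O)c1c(O)cc(O)cc1O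
F5 | step 7 | (2R,3S)-5,7-dihydroxy-2,3-dimethylchroman-4-one | Oc1cc(O)c2c(c1)O[C@H](C)[C@H](C)C2=O
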